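**Strategy.** Everything rests on opening the (Z)-γ-ylidene butenolide: ring O1, C2(=O), C3 (bearing the vinyl arm to ring B), C4, C5 and its exocyclic CH. Step 22 couples a terminal alkyne with a (Z)-3-iodoacrylic acid (C4–C5, Sonogashira) and lets the cis-carboxylate add to the same alkyne (O1–C5, 5-exo-dig), so both bonds, the lactone and the Z-ylidene geometry arise in one operation. The precursors are the ring A tetraenediyne carbinol 15 and the ring B triol iodoacid 26, both with free hydroxyls, so the coupling gives the target directly. Both rings derive from one enol triflate, 5.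

Key step: step 22

Remark on the chemistry: the silyl groups are removed before the key step (steps 12 and 14), because the coupling tolerates free hydroxyls and the finished butenolide then never meets fluoride. The descriptor of the ring B quaternary carbinol carbon reads S with ethynyl (18, 19) and R with vinyl (20 onward) without any change in space. Polyenes from 9 onward are handled under argon in the dark.

**Route**

Step 1
Reactants: 1 ketoisophorone
Product: 2 (6R)-2,2,6-trimethylcyclohexane-1,4-dione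
Conditions: ene-reductase OYE1 (old yellow enzyme), NADP+ (cat.), D-glucose, glucose dehydrogenase, phosphate buffer pH 7, 30 °C
Reagents that add atoms: none
Why: Enzymatic conjugate reduction of the enedione C=C by an ene-reductase is an established entry to (R)-levodione, the enzyme pocket fixing C6 as R.

Step 2
Reactants: 2 (6R)-2,2,6-trimethylcyclohexane-1,4-dione
Product: 3 (4R,6R)-4-hydroxy-2,2,6-trimethylcyclohexan-1-one
Conditions: L-Selectride, THF, −78 °C
Reagents that add atoms: none
Why: Hydride reduction of the unhindered C4 ketone only; the bulky borohydride attacks equatorially, away from the axial methyl of the gem-dimethyl carbon (3,3,5-trimethylcyclohexanone model), and should give the axial alcohol trans to the C6 methyl (4R).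

Step 3
Reactants: 3 (4R,6R)-4-hydroxy-2,2,6-trimethylcyclohexan-1-one
Product: 4 (4R,6R)-4-[(tert-butyldimethylsilyl)oxy]-2,2,6-trimethylcyclohexan-1-one
Conditions: TBSCl, imidazole, DMF, rt
Reagents that add atoms: tert-butyldimethylsilyl chloride, CC(C)(C)[Si](C)(C)Cl
Why: Standard silyl ether formation, needed because step 4 uses a strong base and a triflating agent.

Step 4
Reactants: 4 (4R,6R)-4-[(tert-butyldimethylsilyl)oxy]-2,2,6-trimethylcyclohexan-1-one
Product: 5 (4R)-4-[(tert-butyldimethylsilyl)oxy]-2,6,6-trimethylcyclohex-1-en-1-yl trifluoromethanesulfonate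
Conditions: LDA, THF, −78 °C; PhNTf2, −78 to 0 °C
Reagents that add atoms: N-phenylbis(trifluoromethanesulfonimide), O=S(=O)(N(c1ccccc1)S(=O)(=O)C(F)(F)F)C(F)(F)F
Why: Enolate O-triflation; the ketone has a single α-hydrogen, so only one enol triflate can form, C6 becomes sp2 and the C4 stereocentre is untouched.

Step 5
Reactants: 5 ring enol triflate; 6 (E)-3-methylpent-2-en-4-yn-1-ol
Product: 7 (2E)-5-{(4R)-4-[(tert-butyldimethylsilyl)oxy]-2,6,6-trimethylcyclohex-1-en-1-yl}-3-methylpent-2-en-4-yn-1-ol
Conditions: Pd(PPh3)4 (cat.), CuI (cat.), iPr2NH, DMF, 40 °C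
Reagents that add atoms: none
Why: Sonogashira coupling of an enol triflate with a terminal enyne, which tolerates the free allylic alcohol and keeps the E geometry of 6.

Step 6
Reactants: 7 ring A dienynol
Product: 8 (2E)-5-{(4R)-4-[(tert-butyldimethylsilyl)oxy]-2,6,6-trimethylcyclohex-1-en-1-yl}-3-methylpent-2-en-4-ynal
Conditions: MnO2, CH2Cl2, rt
Reagents that add atoms: none
Why: Chemoselective MnO2 oxidation of a primary allylic alcohol to the enal, leaving alkyne, silyl ether and alkene geometry alone.

Step 7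
Reactants: 8 ring A enynal
Product: 9 (2E,4E)-7-{(4R)-4-[(tert-butyldimethylsilyl)oxy]-2,6,6-trimethylcyclohex-1-en-1-yl}-5-methylhepta-2,4-dien-6-ynal
Conditions: Ph3P=CHCHO, toluene, 80 °C
Reagents that add atoms: (triphenylphosphoranylidene)acetaldehyde, O=CC=P(c1ccccc1)(c1ccccc1)c1ccccc1
Why: Wittig reaction with a stabilised formyl ylide should add two carbons as an (E)-enal, the vinylogous product being less electrophilic than 8.

Step 8
Reactants: 6 (E)-3-methylpent-2-en-4-yn-1-ol
Product: 11 (2E)-3-methyl-5-(trimethylsilyl)pent-2-en-4-yn-1-ol, via doubly silylated enynol 10 (not isolated)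
Conditions: n-BuLi (2.1 equiv), THF, −78 °C; TMSCl (2.2 equiv); 1 M HCl, 0 °C
Reagents that add atoms: chlorotrimethylsilane, C[Si](C)(C)Cl
Why: Alkoxide and acetylide are both silylated, and dilute acid then cleaves only the O–Si bond of 10 (alkyne protection by C-silylation).

Step 9
Reactants: 11 (2E)-3-methyl-5-(trimethylsilyl)pent-2-en-4-yn-1-ol
Product: 12 [(3E)-5-bromo-3-methylpent-3-en-1-yn-1-yl]trimethylsilane
Conditions: CBr4, PPh3, CH2Cl2, 0 °C
Reagents that add atoms: carbon tetrabromide, BrC(Br)(Br)Br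
Why: Appel bromination of a primary allylic alcohol under neutral conditions, without allylic transposition at this primary centre.

Step 10
Reactants: 12 allylic bromide
Product: 13 diethyl [(2E)-3-methyl-5-(trimethylsilyl)pent-2-en-4-yn-1-yl]phosphonate
Conditions: P(OEt)3, neat, 110 °C
Reagents that add atoms: triethyl phosphite, CCOP(OCC)OCC
Why: Michaelis–Arbuzov reaction of an allylic bromide gives the phosphonate for an E-selective olefination.

Step 11
Reactants: 13 enyne phosphonate; 9 ring A dienynal
Product: 14 tert-butyl{[(1R)-4-[(3E,5E,7E,9E)-3,10-dimethyl-12-(trimethylsilyl)dodeca-3,5,7,9-tetraene-1,11-diyn-1-yl]-3,5,5-trimethylcyclohex-3-en-1-yl]oxy}dimethylsilane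
Conditions: NaHMDS, THF, −78 to 0 °C
Reagents that add atoms: none
Why: Horner–Wadsworth–Emmons olefination with an allylic phosphonate anion should form the central double bond mainly E; any Z isomer would be removed by chromatography or equilibrated (cat. I2) to the all-E polyene.

Step 12
Reactants: 14 doubly silylated tetraenediyne
Product: 15 (1R)-4-[(3E,5E,7E,9E)-3,10-dimethyldodeca-3,5,7,9-tetraene-1,11-diyn-1-yl]-3,5,5-trimethylcyclohex-3-en-1-ol
Conditions: TBAF, THF, 0 °C to rt
Reagents that add atoms: none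
Why: Fluoride-mediated desilylation should remove the alkynyl trimethylsilyl group and the secondary silyl ether in one operation, giving the terminal alkyne and the free ring A carbinol.

Step 13
Reactants: 5 ring enol triflate
Product: 16 tert-butyldimethyl{[(1R)-3,5,5-trimethyl-4-[(trimethylsilyl)ethynyl]cyclohex-3-en-1-yl]oxy}silane
Conditions: ethynyltrimethylsilane, Pd(PPh3)4 (cat.), CuI (cat.), iPr2NH, DMF, 40 °C
Reagents that add atoms: ethynyltrimethylsilane, C#C[Si](C)(C)C
Why: Sonogashira coupling of the enol triflate installs the two carbons that become the vinyl arm of ring B.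

Step 14
Reactants: 16 silylated ring enyne
Product: 17 (1R)-4-ethynyl-3,5,5-trimethylcyclohex-3-en-1-ol
Conditions: TBAF, THF, rt
Reagents that add atoms: none
Why: Fluoride cleaves both silicon groups, freeing the terminal alkyne and the homoallylic hydroxyl that must direct step 15.

Step 15
Reactants: 17 ring enynol
Product: 18 (1S,3S,6S)-6-ethynyl-1,5,5-trimethyl-7-oxabicyclo[4.1.0]heptan-3-ol (epoxide cis to the hydroxyl)
Conditions: VO(acac)2 (cat.), t-BuOOH, toluene, rt to 40 °C
Reagents that add atoms: tert-butyl hydroperoxide, CC(C)(C)OO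
Why: Vanadium-catalysed hydroxyl-directed epoxidation of a homoallylic alcohol should deliver oxygen to the ring face cis to the carbinol, fixing the C–O bond at the alkyne-bearing carbon in its final configuration; the alkyne is inert.

Step 16
Reactants: 18 syn-epoxy alcohol
Product: 19 (1S,2R,4S)-1-ethynyl-2,6,6-trimethylcyclohexane-1,2,4-triol
Conditions: H2SO4 (0.05 M), THF/H2O, 0 °C
Reagents that add atoms: water, O
Why: Acid-catalysed anti hydrolysis of a tetrasubstituted epoxide (trans-diaxial, Fürst–Plattner opening); water should attack the methyl-bearing carbon with inversion, because the other epoxide carbon is neopentylic and deactivated by the ethynyl group, which gives the trans diol with the new hydroxyl trans to the secondary carbinol.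

Step 17
Reactants: 19 alkynyl triol
Product: 20 (1R,2R,4S)-2,6,6-trimethyl-1-[(E)-2-(tributylstannyl)ethenyl]cyclohexane-1,2,4-triol
Conditions: Bu3SnH, PdCl2(PPh3)2 (cat.), THF, 0 °C
Reagents that add atoms: tributyltin hydride, CCCC[SnH](CCCC)CCCC
Why: Palladium-catalysed syn hydrostannation of a hindered tertiary propargylic alcohol should place tin on the terminal carbon and give the (E)-vinylstannane, with free hydroxyls tolerated.

Step 18
Reactants: 21 methyl 3-(trimethylsilyl)prop-2-ynoate
Product: 23 methyl (2E)-2-iodo-3-(trimethylsilyl)prop-2-enoate (silicon cis to the ester), via vinylstannane 22 (not isolated)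
Conditions: Bu3SnH, Pd(PPh3)4 (cat.), THF, rt; I2, CH2Cl2, 0 °C
Reagents that add atoms: tributyltin hydride, CCCC[SnH](CCCC)CCCC (tin is carried only by 22); iodine, II
Why: Palladium-catalysed hydrostannation of an ynoate puts tin α to the ester by syn addition (also β to silicon), and iododestannylation proceeds with retention, so silicon ends cis to the ester.

Step 19
Reactants: 20 ring B vinylstannane; 23 methyl 2-iodo-3-silylacrylate
Product: 24 methyl (2Z)-2-{(E)-2-[(1R,2R,4S)-1,2,4-trihydroxy-2,6,6-trimethylcyclohexyl]ethenyl}-3-(trimethylsilyl)prop-2-enoate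
Conditions: Pd2(dba)3 (cat.), AsPh3 (cat.), CuI (cat.), DMF, rt to 40 °C
Reagents that add atoms: none
Why: Stille coupling of a vinylstannane with an α-iodoacrylate should join the arm to the acrylate α-carbon with retention of both alkene geometries.

Step 20
Reactants: 24 silyl dienoate triol
Product: 25 methyl (2Z)-3-iodo-2-{(E)-2-[(1R,2R,4S)-1,2,4-trihydroxy-2,6,6-trimethylcyclohexyl]ethenyl}prop-2-enoate
Conditions: NIS, HFIP, 0 °C, dark
Reagents that add atoms: N-iodosuccinimide, O=C1CCC(=O)N1I
Why: Electrophilic ipso-iododesilylation of the vinylsilane (the cation formed is β to silicon and allylic) should replace silicon by iodine with retention, leaving iodine cis to the ester.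

Step 21
Reactants: 25 iodo dienoate triol
Product: 26 (2Z)-3-iodo-2-{(E)-2-[(1R,2R,4S)-1,2,4-trihydroxy-2,6,6-trimethylcyclohexyl]ethenyl}prop-2-enoic acid
Conditions: LiOH, THF/H2O, 0 °C to rt; acidic work-up (1 M HCl, pH 3)
Reagents that add atoms: lithium hydroxide, [Li+].[OH-]
Why: Ester saponification at low temperature; the acrylate has no α-hydrogen, so elimination cannot occur and the cis iodide–carboxyl geometry should be kept.

Step 22
Reactants: 15 ring A tetraenediyne carbinol; 26 ring B triol iodoacid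
Product: 28 target, via enynoic acid 27 (not isolated)
Conditions: Pd(PPh3)4 (cat.), CuI (cat.), Et3N, DMF, rt, dark
Reagents that add atoms: none
Why: Oxidative addition of vinyl iodide 26 to zerovalent palladium is followed by alkynyl transfer from copper and C–C reductive elimination, which creates the C4–C5 bond and leaves enynoic acid 27 as its triethylammonium salt. Because the carboxylate sits cis to the new alkyne, it should attack the nearer alkyne carbon from the side opposite the coordinated metal, and replacement of the metal by a proton leaves hydrogen anti to the lactone oxygen, i.e. the Z ylidene. The closest known reaction type is the one-flask Sonogashira coupling and lactonisation of (Z)-3-iodoalkenoic acids with 1-alkynes to (Z)-γ-ylidene butenolides. The single ring formed is the five-membered lactone, closed in the 5-exo-dig mode by O1 on C5. No stereocentre is created; the only new stereoelement is the exocyclic double bond, set by the anti addition. The step needs 5-exo rather than 6-endo closure and Z geometry, which the fixed cis carboxyl–alkyne arrangement and the unhindered conjugated alkyne favour, while room temperature and amine buffering should leave the tetraene, the carbinols and the tertiary diol intact.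

**Compound list**

1 | ketoisophorone (2,6,6-trimethylcyclohex-2-ene-1,4-dione) | CC1=CC(=O)CC(C)(C)C1=O | starting material
2 | (6R)-2,2,6-trimethylcyclohexane-1,4-dione | C[C@@H]1CC(=O)CC(C)(C)C1=O | intermediate
3 | (4R,6R)-4-hydroxy-2,2,6-trimethylcyclohexan-1-one (hydroxyl trans to the C6 methyl) | C[C@@H]1C[C@@H](O)CC(C)(C)C1=O | intermediate
4 | (4R,6R)-4-[(tert-butyldimethylsilyl)oxy]-2,2,6-trimethylcyclohexan-1-one | C[C@@H]1C[C@@H](O[Si](C)(C)C(C)(C)C)CC(C)(C)C1=O | intermediate
5 | (4R)-4-[(tert-butyldimethylsilyl)oxy]-2,6,6-trimethylcyclohex-1-en-1-yl trifluoromethanesulfonate | CC1=C(OS(=O)(=O)C(F)(F)F)C(C)(C)C[C@H](O[Si](C)(C)C(C)(C)C)C1 | intermediate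
6 | (E)-3-methylpent-2-en-4-yn-1-ol | C#C/C(C)=C/CO | starting material
7 | (2E)-5-{(4R)-4-[(tert-butyldimethylsilyl)oxy]-2,6,6-trimethylcyclohex-1-en-1-yl}-3-methylpent-2-en-4-yn-1-ol | CC1=C(C#C/C(C)=C/CO)C(C)(C)C[C@H](O[Si](C)(C)C(C)(C)C)C1 | intermediate
8 | (2E)-5-{(4R)-4-[(tert-butyldimethylsilyl)oxy]-2,6,6-trimethylcyclohex-1-en-1-yl}-3-methylpent-2-en-4-ynal | CC1=C(C#C/C(C)=C/C=O)C(C)(C)C[C@H](O[Si](C)(C)C(C)(C)C)C1 | intermediate
9 | (2E,4E)-7-{(4R)-4-[(tert-butyldimethylsilyl)oxy]-2,6,6-trimethylcyclohex-1-en-1-yl}-5-methylhepta-2,4-dien-6-ynal | CC1=C(C#C/C(C)=C/C=C/C=O)C(C)(C)C[C@H](O[Si](C)(C)C(C)(C)C)C1 | intermediate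
10 | trimethyl{[(2E)-3-methyl-5-(trimethylsilyl)pent-2-en-4-yn-1-yl]oxy}silane | C[Si](C)(C)C#C/C(C)=C/CO[Si](C)(C)C | intermediate
11 | (2E)-3-methyl-5-(trimethylsilyl)pent-2-en-4-yn-1-ol | C[Si](C)(C)C#C/C(C)=C/CO | intermediate
12 | [(3E)-5-bromo-3-methylpent-3-en-1-yn-1-yl]trimethylsilane | C[Si](C)(C)C#C/C(C)=C/CBr | intermediate
13 | diethyl [(2E)-3-methyl-5-(trimethylsilyl)pent-2-en-4-yn-1-yl]phosphonate | CCOP(=O)(OCC)C/C=C(C)/C#C[Si](C)(C)C | intermediate
14 | tert-butyl{[(1R)-4-[(3E,5E,7E,9E)-3,10-dimethyl-12-(trimethylsilyl)dodeca-3,5,7,9-tetraene-1,11-diyn-1-yl]-3,5,5-trimethylcyclohex-3-en-1-yl]oxy}dimethylsilane | CC1=C(C#C/C(C)=C/C=C/C=C/C=C(C)/C#C[Si](C)(C)C)C(C)(C)C[C@H](O[Si](C)(C)C(C)(C)C)C1 | intermediate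
15 | (1R)-4-[(3E,5E,7E,9E)-3,10-dimethyldodeca-3,5,7,9-tetraene-1,11-diyn-1-yl]-3,5,5-trimethylcyclohex-3-en-1-ol | CC1=C(C#C/C(C)=C/C=C/C=C/C=C(C)/C#C)C(C)(C)C[C@H](O)C1 | intermediate
16 | tert-butyldimethyl{[(1R)-3,5,5-trimethyl-4-[(trimethylsilyl)ethynyl]cyclohex-3-en-1-yl]oxy}silane | CC1=C(C#C[Si](C)(C)C)C(C)(C)C[C@H](O[Si](C)(C)C(C)(C)C)C1 | intermediate
17 | (1R)-4-ethynyl-3,5,5-trimethylcyclohex-3-en-1-ol | CC1=C(C#C)C(C)(C)C[C@H](O)C1 | intermediate
18 | (1S,3S,6S)-6-ethynyl-1,5,5-trimethyl-7-oxabicyclo[4.1.0]heptan-3-ol (epoxide cis to hydroxyl) | C#C[C@]12O[C@@]1(C)C[C@@H](O)CC2(C)C | intermediate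
19 | (1S,2R,4S)-1-ethynyl-2,6,6-trimethylcyclohexane-1,2,4-triol | C#C[C@@]1(O)C(C)(C)C[C@H](O)C[C@@]1(C)O | intermediate
20 | (1R,2R,4S)-2,6,6-trimethyl-1-[(E)-2-(tributylstannyl)ethenyl]cyclohexane-1,2,4-triol | CCCC[Sn](CCCC)(CCCC)/C=C/[C@@]1(O)C(C)(C)C[C@H](O)C[C@@]1(C)O | intermediate
21 | methyl 3-(trimethylsilyl)prop-2-ynoate | COC(=O)C#C[Si](C)(C)C | starting material
22 | methyl (2E)-2-(tributylstannyl)-3-(trimethylsilyl)prop-2-enoate (silicon cis to ester) | COC(=O)/C(=C\[Si](C)(C)C)[Sn](CCCC)(CCCC)CCCC | intermediate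
23 | methyl (2E)-2-iodo-3-(trimethylsilyl)prop-2-enoate (silicon cis to ester) | COC(=O)/C(I)=C\[Si](C)(C)C | intermediate
24 | methyl (2Z)-2-{(E)-2-[(1R,2R,4S)-1,2,4-trihydroxy-2,6,6-trimethylcyclohexyl]ethenyl}-3-(trimethylsilyl)prop-2-enoate | COC(=O)/C(=C\[Si](C)(C)C)/C=C/[C@@]1(O)C(C)(C)C[C@H](O)C[C@@]1(C)O | intermediate
25 | methyl (2Z)-3-iodo-2-{(E)-2-[(1R,2R,4S)-1,2,4-trihydroxy-2,6,6-trimethylcyclohexyl]ethenyl}prop-2-enoate | COC(=O)/C(=C\I)/C=C/[C@@]1(O)C(C)(C)C[C@H](O)C[C@@]1(C)O | intermediate
26 | (2Z)-3-iodo-2-{(E)-2-[(1R,2R,4S)-1,2,4-trihydroxy-2,6,6-trimethylcyclohexyl]ethenyl}prop-2-enoic acid | OC(=O)/C(=C\I)/C=C/[C@@]1(O)C(C)(C)C[C@H](O)C[C@@]1(C)O | intermediate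
27 | (Z)-2-en-4-ynoic acid from coupling of 15 and 26 (carboxyl cis to the new alkynyl group, all-E tetraene) | CC1=C(C#C/C(C)=C/C=C/C=C/C=C(C)/C#C/C=C(/C=C/[C@@]2(O)C(C)(C)C[C@H](O)C[C@@]2(C)O)C(O)=O)C(C)(C)C[C@H](O)C1 | intermediate
28 | (5Z)-5-[(2E,4E,6E,8E)-11-[(4R)-4-hydroxy-2,6,6-trimethylcyclohex-1-en-1-yl]-2,9-dimethylundeca-2,4,6,8-tetraen-10-yn-1-ylidene]-3-{(E)-2-[(1R,2R,4S)-1,2,4-trihydroxy-2,6,6-trimethylcyclohexyl]ethenyl}furan-2(5H)-one | CC1=C(C#C/C(C)=C/C=C/C=C/C=C(C)/C=C2C=C(/C=C/[C@@]3(O)C(C)(C)C[C@H](O)C[C@@]3(C)O)C(=O)O/2)C(C)(C)C[C@H](O)C1 | target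

**Step count**

Total: 22 steps. Longest linear sequence: 13 steps (steps 1–4, 13–17, 19–22).

**Steps most likely to fail, with fallbacks**

1. Step 16. The protonated epoxide may ionise instead of being displaced, so that regiocontrol (attack at the ethynyl-bearing carbon), stereocontrol (capture of a cation from either face) or the skeleton (proton loss, ring contraction) is lost. The fallback sets out from 18 and comes back at 19, and delivers the oxygen intramolecularly instead.
   - Mitsunobu inversion of the carbinol of 18 with benzoic acid (PPh3, DIAD) would give the inverted epoxy benzoate F1, whose ester lies on the face opposite the epoxide oxygen and 1,3 to the methyl-bearing epoxide carbon.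
   - BF3·OEt2 in CH2Cl2 then lets the ester carbonyl open the epoxide at that carbon with inversion through a six-membered dioxanylium ion (neighbouring-group participation, which cannot reach the other epoxide carbon). Aqueous quench gives the hydroxy benzoate F2.
   - Methanolysis (K2CO3, MeOH) gives the carbinol-epimeric triol F3.
   - Oxidation of its only secondary alcohol (Dess–Martin periodinane) gives the β-hydroxy ketone F4.
   - Hydroxyl-directed reduction with Me4NBH(OAc)3 (hydride delivered from the β-hydroxyl, 1,3-anti) returns 19.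

2. Step 22. The lactonisation may stall after the cross-coupling or close in the 6-endo sense, and the unprotected acid and polyene may degrade during a slow palladium/copper reaction. The fallback sets out from 25 and 15 and comes back at 28, separating the two events.
   - Sonogashira coupling of ester 25 with 15 (Pd(PPh3)4, CuI, Et3N, THF) gives the methyl (Z)-enynoate F5.
   - LiOH saponification gives acid 27, now isolated.
   - Ag2CO3-catalysed 5-exo-dig lactonisation in acetone, a known Z-selective cyclisation of (Z)-2-en-4-ynoic acids, gives 28.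

3. Step 7. The stabilised formyl ylide may react sluggishly with the β,β-disubstituted enynal or homologate twice. The fallback sets out from 8 and comes back at 9, through a stepwise ester route.
   - Horner–Wadsworth–Emmons reaction of 8 with triethyl phosphonoacetate (NaH, THF) gives the ethyl (2E,4E)-dienynoate F6.
   - DIBAL-H reduction (CH2Cl2, −78 °C) gives the dienynol F7.
   - MnO2 oxidation gives 9.

Further compounds
F1 | step 16 | (1S,3R,6S)-6-ethynyl-1,5,5-trimethyl-7-oxabicyclo[4.1.0]heptan-3-yl benzoate (ester trans to the epoxide oxygen) | C#C[C@]12O[C@@]1(C)C[C@H](OC(=O)c3ccccc3)CC2(C)C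
F2 | step 16 | secondary benzoate of the carbinol-epimeric triol (tertiary hydroxyls free, trans diol) | C#C[C@@]1(O)C(C)(C)C[C@@H](OC(=O)c2ccccc2)C[C@@]1(C)O
F3 | step 16 | (1S,2R,4R)-1-ethynyl-2,6,6-trimethylcyclohexane-1,2,4-triol | C#C[C@@]1(O)C(C)(C)C[C@@H](O)C[C@@]1(C)O
F4 | step 16 | (3R,4S)-4-ethynyl-3,4-dihydroxy-3,5,5-trimethylcyclohexan-1-one | C#C[C@@]1(O)C(C)(C)CC(=O)C[C@@]1(C)O
F5 | step 22 | methyl ester of enynoic acid 27 | CC1=C(C#C/C(C)=C/C=C/C=C/C=C(C)/C#C/C=C(/C=C/[C@@]2(O)C(C)(C)C[C@H](O)C[C@@]2(C)O)C(=O)OC)C(C)(C)C[C@H](O)C1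
F6 | step 7 | ethyl (2E,4E)-7-{(4R)-4-[(tert-butyldimethylsilyl)oxy]-2,6,6-trimethylcyclohex-1-en-1-yl}-5-methylhepta-2,4-dien-6-ynoate | CC1=C(C#C/C(C)=C/C=C/C(=O)OCC)C(C)(C)C[C@H](O[Si](C)(C)C(C)(C)C)C1
F7 | step 7 | (2E,4E)-7-{(4R)-4-[(tert-butyldimethylsilyl)oxy]-2,6,6-trimethylcyclohex-1-en-1-yl}-5-methylhepta-2,4-dien-6-yn-1-ol | CC1=C(C#C/C(C)=C/C=C/CO)C(C)(C)C[C@H](O[Si](C)(C)C(C)(C)C)C1
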